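## Structural features

Bisoflavolin K (18) is an achiral, fully aromatic dimer of two isoflavones, that is, of two 3-aryl-4H-chromen-4-one units. The first unit is a 7-hydroxychromenone whose C3 carries a phenyl ring (ring B) with a hydroxyl group at C4' and the linking ether oxygen at C3'. The second is an 8-chloro-7-hydroxychromenone whose C3 carries a phenyl ring with that same ether oxygen at C4'. There is no stereocentre, so the problem is one of constitution: the halves differ only in one chlorine atom and in the meta or para position of the ether oxygen, and each ring A must end on the correct side. A late chlorination could not tell the two 7-hydroxychromenones or the activated ring B apart, so the chlorine at C8 has to arrive with a building block. Fragile features are the three free phenols (oxidation), C2 of each pyranone (ring opening by hydroxide or other nucleophiles) and the aryl chloride (lost under hydrogenolysis); the diaryl ether is robust. The real difficulty is to build two different pyranone rings on an unsymmetrical diaryl ether while keeping the two nearly identical halves distinguishable. The key step exploits the fact that in each chromenone C3 bears both the ring-B aryl group and the C4 carbonyl while C2 is a CH at the aldehyde oxidation level, the 2-aryl-3-oxopropanal array that results when the aroyl group of a chalcone epoxide moves to the benzylic carbon.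

## Logic of the disconnections

18 to 17: the three phenolic O–H bonds are traced back to O–CH3 bonds. The methyl ethers come with cheap building blocks and survive base, peroxide and BF3, so 17 can be handled without concern for oxidation. The forward step must cleave aryl methyl ethers with a Lewis acid, not with a base or nucleophile that would open the pyranones, and must leave the aryl chloride and the diaryl ether alone.

17 to 15 (through 16): both O1–C2 bonds of the pyranone rings are cut, which reveals in each half a phenol and a formyl group; the phenols are carried as benzyl ethers. This removes both heterocycles and leaves an open-chain bis(β-keto aldehyde). The forward step needs a debenzylation that is not a hydrogenolysis (because of the chlorine) and does not touch the methyl ethers, followed by acid-induced cyclodehydration.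

15 to 14: both C3–C4 bonds (aroyl carbonyl carbon to the diaryl-substituted methine) are cut, each aroyl group is returned to the formyl carbon, and an oxirane is placed across the two sp3 carbons. Two 1,3-dicarbonyl arrays thereby become two enone epoxides that one reagent can process together. The forward step demands ionisation at the aryl-bearing oxirane carbon only, migration of the aroyl group and not of hydride, blocked 2'-oxygens, and the same outcome in both halves although their cation-stabilising groups differ.

14 to 13: the four oxirane C–O bonds are removed to give two E-enones. This deletes all stereocentres. The forward oxidation must be nucleophilic so that the electron-rich arenes are spared, and it must give trans epoxides.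

13 to 10 and 12: the Cα=Cβ bond of the non-chlorinated enone is cut by a retro-aldol condensation, which splits off one ring A as a methyl ketone. The forward condensation has to take place at an aldehyde in the presence of an enone.

10 to 4 and 8 (through 9): the Cα=Cβ bond of the chlorinated enone is cut in the same way, and the remaining aldehyde is masked as a dioxolane. With one aldehyde free and one masked, each ketone is delivered to its own side without any selectivity between like groups. The acetal must survive base and be removable with dilute acid.

4 to 2 and 3, and 2 to 1: the diaryl ether C–O bond is cut on the side of the ring that carries a para formyl group, because only that ring is activated for addition–elimination. Two simple benzaldehydes result. The phenol partner must not carry a free aldehyde, hence the acetal 2.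

12 to 11, and 8 to 7 to 6 to 5: the O–benzyl bonds, one O–methyl bond and the aryl–acetyl C–C bond are cut. The chlorine is thus bought with 5, whose two reactive positions are equivalent, so acylation gives one regioisomer. The monomethylation must distinguish the free from the chelated hydroxyl.

## Other disconnections considered

Alternative 1: The cut is made at both C4–C4a bonds, between each pyranone carbonyl carbon and its ring A.
- Forward step: the diacid A2, a bis(3-aryloxy-2-arylacrylic acid) on the same diaryl ether core, would be treated with P2O5 in CH3SO3H. Each acid becomes an acylium-type electrophile and attacks the ortho position of its own aryloxy ring, closing both pyranones to give A1, the tri-O-methyl ether of the target, which is the same compound as 17.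
- In favour: ring closure and C–C bond formation are one event, no labile aldehyde is involved, and in the chlorinated half only one ortho position is free (para to the methoxy group), so the regiochemistry there is certain.
- Against: the non-chlorinated aryloxy ring has two open ortho positions, so a 5-methoxy isomer is possible. The chlorine deactivates its ring towards acylation. The hot acid could acylate or sulfonylate the electron-rich central rings. A2 must be built by joining two different phenols, A3 and A4, to two nearly identical acrylate termini, which brings back the differentiation problem without the simple acetal device of 4, and A4 is a much less common building block than 5.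
- Comparison: on structure the two plans are equal in how chlorine is placed, since both use a pre-chlorinated ring. On mechanism, electrophilic aromatic substitution replaces a cationic 1,2-shift, and the alternative is the better on robustness, because A2 and A1 are stable whereas 15 is not. On step economy no gain is expected: A1 joins the chosen route at 17 with the same final demethylation, and the way to A2 (a bis-arylacetate on the diaryl ether, two formylations, two separate O-arylations) should be at least as long as the way to 15.

Alternative 2: The cut removes two ring C–C bonds of the para-phenylene ring, so that ring is built de novo.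
- Forward step: methyl coumalate A5 (electron-poor 2-pyranone diene) and the aryl ethynyl ether A6 (electron-rich dienophile) would combine in an inverse-demand [4+2] addition. The bridged lactone loses CO2 to give the benzoate A7, the para arrangement following from bonding of the nucleophilic alkyne terminus to C6 of the pyranone.
- In favour: a regiodefined ring synthesis without metal or base, with the ether oxygen already in place.
- Against: it solves only the diaryl ether, which step 2 of the chosen plan makes in one operation from commercial materials. A6 needs its own multistep preparation through a dichlorovinyl ether and strong base, is thermally sensitive, and must carry the acid-labile dioxolane. A7 is at the ester level and must be reduced to reach 4. The isoflavone rings still require a separate key step.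
- Comparison: on structure it builds a ring that can be bought as 3. On mechanism, a pericyclic sequence replaces addition–elimination, and the two are equal in regiochemical certainty, since both give only the para ether. On step economy the alternative is clearly the longer by several steps.

Alternative 3: The cut is made at both C3–C1' bonds, between C3 of each chromenone and its ring B.
- Forward step: the bis(2'-hydroxychalcone) A8 would be treated with Tl(NO3)3 in methanol. Methanol adds to each β-carbon and trivalent thallium to each α-carbon; the ring-B aryl group then shifts from Cβ to Cα as monovalent thallium departs, and methanol traps the oxocarbenium ion to give the bis(dimethyl acetal) A9. Acid would close both rings to A1 (identical with 17).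
- In favour: the sequence is biomimetic and shorter. 7 and 11 could be used without benzylation, and no epoxidation or debenzylation is needed. The acetals of A9 are sturdier than the formyl groups of 15. On these points the alternative is the better.
- Against: at least one equivalent of highly toxic Tl(NO3)3 per enone is consumed. Free 2'-hydroxychalcones can divert to aurones under trivalent thallium and equilibrate with flavanones. The ring-B aryl group must itself migrate, which is a stricter electronic demand than the chosen plan makes of the same rings, where they only have to stabilise a benzylic cation; the para-aryloxyphenyl ring of the chlorinated half is the weak point.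
- Comparison: on structure the plans are equal, with the same bis-chalcone skeleton and the same building blocks. On mechanism, an oxidative aryl shift stands against a redox-neutral acyl shift of an epoxide. On step economy the alternative is the better by about three steps. The chosen plan is preferred because it avoids stoichiometric thallium and asks less of the weaker ring B.

Key step: step 10

Assumption on the chemistry: the two oxirane units of 14 are too far apart to influence each other, so 14 is expected as a mixture of two racemic diastereomers (one is drawn) and is used as such, since step 10 removes all four stereocentres.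

## Route

Step 1
Reactants: 1 isovanillin (3-hydroxy-4-methoxybenzaldehyde)
Product: 2 2-(3-hydroxy-4-methoxyphenyl)-1,3-dioxolane
Conditions: HOCH2CH2OH, cat. p-TsOH, toluene, reflux (Dean–Stark); Et3N quench
Reagents that add atoms: ethylene glycol, OCCO
Why: Acid-catalysed acetalisation driven by azeotropic removal of water; the phenol is meta to the acetal carbon, so no quinone methide pathway threatens the product once the acid is neutralised. The dioxolane keeps this formyl group silent so that the two aldehydes of the later diaryl ether can be used one after the other.

Step 2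
Reactants: 2 2-(3-hydroxy-4-methoxyphenyl)-1,3-dioxolane; 3 4-fluorobenzaldehyde
Product: 4 4-[5-(1,3-dioxolan-2-yl)-2-methoxyphenoxy]benzaldehyde
Conditions: K2CO3, DMF, 110 °C
Reagents that add atoms: none
Why: Nucleophilic aromatic substitution through a Meisenheimer intermediate: the para-formyl group activates displacement of fluoride by the phenoxide of 2, and the dioxolane is inert to carbonate base.

Step 3
Reactants: 5 2-chlororesorcinol (2-chlorobenzene-1,3-diol)
Product: 6 1-(3-chloro-2,4-dihydroxyphenyl)ethanone
Conditions: AcOH, BF3·OEt2, 90 °C; then aq. NaOAc
Reagents that add atoms: acetic acid, CC(=O)O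
Why: Friedel–Crafts C-acylation of a resorcinol (Nencki type) with the acid activated by BF3; C4 and C6 of 5 are equivalent and are the only positions ortho to one hydroxyl and para to the other, so one regioisomer is expected. The ketone product is deactivated towards a second acylation.

Step 4
Reactants: 6 1-(3-chloro-2,4-dihydroxyphenyl)ethanone
Product: 7 1-(3-chloro-2-hydroxy-4-methoxyphenyl)ethanone
Conditions: MeI (1.1 equiv), K2CO3 (1.1 equiv), acetone, 40 °C
Reagents that add atoms: iodomethane, CI
Why: Williamson etherification under stoichiometric control; the 2-hydroxyl is held in a hydrogen bond to the acetyl oxygen and is the less nucleophilic, so the 4-hydroxyl should be methylated selectively, as in the analogous monomethylation of 2,4-dihydroxyacetophenone.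

Step 5
Reactants: 7 1-(3-chloro-2-hydroxy-4-methoxyphenyl)ethanone
Product: 8 1-[2-(benzyloxy)-3-chloro-4-methoxyphenyl]ethanone
Conditions: BnBr, K2CO3, cat. KI, DMF, 70 °C
Reagents that add atoms: benzyl bromide, BrCc1ccccc1
Why: Williamson O-benzylation; the chelated, doubly flanked 2-hydroxyl needs a polar aprotic solvent, heat and iodide catalysis, and 7 has no other nucleophilic site.

Step 6
Reactants: 4 4-[5-(1,3-dioxolan-2-yl)-2-methoxyphenoxy]benzaldehyde; 8 1-[2-(benzyloxy)-3-chloro-4-methoxyphenyl]ethanone
Product: 10 3-(4-{(E)-3-[2-(benzyloxy)-3-chloro-4-methoxyphenyl]-3-oxoprop-1-en-1-yl}phenoxy)-4-methoxybenzaldehyde, via acetal chalcone 9 (not isolated)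
Conditions: KOH (0.5 equiv), EtOH–THF, rt; then 2 M HCl, THF, rt
Reagents that add atoms: water, O
Why: Claisen–Schmidt condensation: the enolate of 8 adds to the only free aldehyde of 4 and E1cB loss of water gives the thermodynamically preferred E-enone. Acidification in the same flask hydrolyses the electron-rich aryl dioxolane, while the enone, the benzyl ether and the diaryl ether are stable to dilute acid.

Step 7
Reactants: 11 paeonol (1-(2-hydroxy-4-methoxyphenyl)ethanone)
Product: 12 1-[2-(benzyloxy)-4-methoxyphenyl]ethanone
Conditions: BnBr, K2CO3, cat. KI, DMF, 70 °C
Reagents that add atoms: benzyl bromide, BrCc1ccccc1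
Why: Williamson O-benzylation of the chelated phenol under the same conditions as step 5; the benzyl group will later keep this oxygen away from the epoxide.

Step 8
Reactants: 10 3-(4-{(E)-3-[2-(benzyloxy)-3-chloro-4-methoxyphenyl]-3-oxoprop-1-en-1-yl}phenoxy)-4-methoxybenzaldehyde; 12 1-[2-(benzyloxy)-4-methoxyphenyl]ethanone
Product: 13 (E)-1-[2-(benzyloxy)-4-methoxyphenyl]-3-[3-(4-{(E)-3-[2-(benzyloxy)-3-chloro-4-methoxyphenyl]-3-oxoprop-1-en-1-yl}phenoxy)-4-methoxyphenyl]prop-2-en-1-one (bis-chalcone)
Conditions: KOH (0.5 equiv), EtOH–THF, 0 °C → rt
Reagents that add atoms: none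
Why: Second Claisen–Schmidt condensation, now at the unmasked aldehyde; the enolate of 12 should add to the aldehyde faster than to the β-carbon of the existing enone, and dehydration makes the addition practically irreversible. The 2'-benzyl ethers rule out flavanone formation.

Step 9
Reactants: 13 bis-chalcone
Product: 14 {3-[3-(4-{3-[2-(benzyloxy)-3-chloro-4-methoxybenzoyl]oxiran-2-yl}phenoxy)-4-methoxyphenyl]oxiran-2-yl}[2-(benzyloxy)-4-methoxyphenyl]methanone, both oxiranes trans, racemic, mixture of the two diastereomers that differ in the relation between the two oxiranes
Conditions: 30% H2O2, NaOH (0.5 equiv per enone), MeOH–THF, 0 °C → rt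
Reagents that add atoms: hydrogen peroxide, OO
Why: Weitz–Scheffer nucleophilic epoxidation: hydroperoxide adds to each β-carbon and the enolate closes on oxygen with loss of hydroxide, which spares the electron-rich arenes. Each oxirane gains two stereocentres whose relation is trans, because the intermediate enolate can rotate and closes through the less crowded arrangement; no absolute control and no control between the two distant oxiranes is needed.

Step 10
Reactants: 14 bis(trans-chalcone epoxide)
Product: 15 2-[3-(4-{1-[2-(benzyloxy)-3-chloro-4-methoxyphenyl]-1,3-dioxopropan-2-yl}phenoxy)-4-methoxyphenyl]-3-[2-(benzyloxy)-4-methoxyphenyl]-3-oxopropanal (bis(α-formyl deoxybenzoin), drawn as the keto aldehyde, methine carbons labile)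
Conditions: BF3·OEt2 (2.5 equiv), CH2Cl2, 0 °C → rt, 20 min; cold aq. NaHCO3; used crude
Reagents that add atoms: none
Why: BF3 binds each oxirane oxygen and the C–O bond at the aryl-bearing carbon ionises, because that cation is benzylic and conjugated with a para-methoxy group in one half and a para-aryloxy group in the other, whereas ionisation at the other carbon would put a cation next to a carbonyl group. The aroyl group on the neighbouring carbon then migrates with its bonding electrons to the cationic centre, and the oxygen left behind becomes the formyl oxygen, so each half ends as an aryl ketone whose α-carbon carries the ring-B aryl group and a CHO group. The closest known reaction type is the Lewis-acid (semipinacol-type) rearrangement of trans-chalcone epoxides with 2'-alkoxy groups to α-formyl deoxybenzoins, a classical entry to isoflavones. No ring is closed; the two new C–C bonds are the future C3–C4 bonds and the formyl carbons are the future C2 atoms. No lasting stereocentre is formed: the four oxirane stereocentres are destroyed, and the new methine carbons lie between two carbonyl groups, are largely enolised and disappear on aromatisation, so both diastereomers of 14 converge. Three selectivities are needed: ionisation at the benzylic carbon, acyl migration in preference to hydride migration (which would give a 1,2-diketone), and no participation of the 2'-oxygens. They are secured in that order by the para-oxygen donors on both B rings, by the high migratory aptitude of the electron-rich aroyl groups, and by the benzyl ethers, without which the phenols would close onto the epoxides to give dihydroflavonols or aurones. Short contact and a cold bicarbonate quench are planned because β-keto aldehydes lose the formyl group on long exposure to acid or base.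

Step 11
Reactants: 15 bis(α-formyl deoxybenzoin)
Product: 17 8-chloro-7-methoxy-3-{4-[2-methoxy-5-(7-methoxy-4-oxo-4H-chromen-3-yl)phenoxy]phenyl}-4H-chromen-4-one, via bis(hydroxyaryl) keto aldehyde 16 (not isolated)
Conditions: BCl3, C6HMe5, CH2Cl2, −78 → 0 °C; then 2 M HCl, THF, 50 °C
Reagents that add atoms: none
Why: BCl3 cleaves the two aryl benzyl ethers, helped by chelation to the neighbouring ketone, and pentamethylbenzene traps the benzyl cations; in aqueous acid each freed phenol adds to its formyl group (6-exo-trig hemiacetal formation) and dehydration gives the 4-pyranone. The non-chelated methyl ethers, the aryl chloride and the diaryl ether are not touched at this temperature, which is why a Lewis acid is chosen over hydrogenolysis.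

Step 12
Reactants: 17 tri-O-methyl ether of the target
Product: 18 Bisoflavolin K, 8-chloro-7-hydroxy-3-{4-[2-hydroxy-5-(7-hydroxy-4-oxo-4H-chromen-3-yl)phenoxy]phenyl}-4H-chromen-4-one
Conditions: BBr3 (excess), CH2Cl2, −78 °C → rt; then MeOH, H2O
Reagents that add atoms: none
Why: Lewis-acid dealkylation: each methoxy oxygen binds boron, bromide removes the methyl group by SN2 attack, and the borate esters are hydrolysed on work-up. The chromenones tolerate acid (they are opened only by base), and the diaryl ether and aryl chloride are inert to BBr3.

## Compound list

1 | isovanillin (3-hydroxy-4-methoxybenzaldehyde) | COc1ccc(C=O)cc1O | starting material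
2 | 2-(3-hydroxy-4-methoxyphenyl)-1,3-dioxolane | COc1ccc(C2OCCO2)cc1O | intermediate
3 | 4-fluorobenzaldehyde | O=Cc1ccc(F)cc1 | starting material
4 | 4-[5-(1,3-dioxolan-2-yl)-2-methoxyphenoxy]benzaldehyde | COc1ccc(C2OCCO2)cc1Oc1ccc(C=O)cc1 | intermediate
5 | 2-chlororesorcinol (2-chlorobenzene-1,3-diol) | Oc1cccc(O)c1Cl | starting material
6 | 1-(3-chloro-2,4-dihydroxyphenyl)ethanone | CC(=O)c1ccc(O)c(Cl)c1O | intermediate
7 | 1-(3-chloro-2-hydroxy-4-methoxyphenyl)ethanone | CC(=O)c1ccc(OC)c(Cl)c1O | intermediate
8 | 1-[2-(benzyloxy)-3-chloro-4-methoxyphenyl]ethanone | CC(=O)c1ccc(OC)c(Cl)c1OCc1ccccc1 | intermediate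
9 | (E)-1-[2-(benzyloxy)-3-chloro-4-methoxyphenyl]-3-{4-[5-(1,3-dioxolan-2-yl)-2-methoxyphenoxy]phenyl}prop-2-en-1-one (acetal chalcone) | COc1ccc(C2OCCO2)cc1Oc1ccc(/C=C/C(=O)c2ccc(OC)c(Cl)c2OCc2ccccc2)cc1 | intermediate (not isolated)
10 | 3-(4-{(E)-3-[2-(benzyloxy)-3-chloro-4-methoxyphenyl]-3-oxoprop-1-en-1-yl}phenoxy)-4-methoxybenzaldehyde | COc1ccc(C=O)cc1Oc1ccc(/C=C/C(=O)c2ccc(OC)c(Cl)c2OCc2ccccc2)cc1 | intermediate
11 | paeonol (1-(2-hydroxy-4-methoxyphenyl)ethanone) | CC(=O)c1ccc(OC)cc1O | starting material
12 | 1-[2-(benzyloxy)-4-methoxyphenyl]ethanone | CC(=O)c1ccc(OC)cc1OCc1ccccc1 | intermediate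
13 | (E)-1-[2-(benzyloxy)-4-methoxyphenyl]-3-[3-(4-{(E)-3-[2-(benzyloxy)-3-chloro-4-methoxyphenyl]-3-oxoprop-1-en-1-yl}phenoxy)-4-methoxyphenyl]prop-2-en-1-one (bis-chalcone) | COc1ccc(C(=O)/C=C/c2ccc(OC)c(Oc3ccc(/C=C/C(=O)c4ccc(OC)c(Cl)c4OCc4ccccc4)cc3)c2)c(OCc2ccccc2)c1 | intermediate
14 | {3-[3-(4-{3-[2-(benzyloxy)-3-chloro-4-methoxybenzoyl]oxiran-2-yl}phenoxy)-4-methoxyphenyl]oxiran-2-yl}[2-(benzyloxy)-4-methoxyphenyl]methanone; both oxiranes trans; racemic; drawn with R at the aroyl-bearing and S at the aryl-bearing carbon of the non-chlorinated half and S and R at the corresponding carbons of the chlorinated half; the other pairing forms alongside | COc1ccc(C(=O)[C@@H]2O[C@H]2c2ccc(OC)c(Oc3ccc([C@H]4O[C@@H]4C(=O)c4ccc(OC)c(Cl)c4OCc4ccccc4)cc3)c2)c(OCc2ccccc2)c1 | intermediate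
15 | 2-[3-(4-{1-[2-(benzyloxy)-3-chloro-4-methoxyphenyl]-1,3-dioxopropan-2-yl}phenoxy)-4-methoxyphenyl]-3-[2-(benzyloxy)-4-methoxyphenyl]-3-oxopropanal (keto aldehyde form; methines labile) | COc1ccc(C(=O)C(C=O)c2ccc(OC)c(Oc3ccc(C(C=O)C(=O)c4ccc(OC)c(Cl)c4OCc4ccccc4)cc3)c2)c(OCc2ccccc2)c1 | intermediate
16 | 2-[3-(4-{1-(3-chloro-2-hydroxy-4-methoxyphenyl)-1,3-dioxopropan-2-yl}phenoxy)-4-methoxyphenyl]-3-(2-hydroxy-4-methoxyphenyl)-3-oxopropanal (methines labile) | COc1ccc(C(=O)C(C=O)c2ccc(OC)c(Oc3ccc(C(C=O)C(=O)c4ccc(OC)c(Cl)c4O)cc3)c2)c(O)c1 | intermediate (not isolated)
17 | 8-chloro-7-methoxy-3-{4-[2-methoxy-5-(7-methoxy-4-oxo-4H-chromen-3-yl)phenoxy]phenyl}-4H-chromen-4-one | COc1ccc2c(=O)c(-c3ccc(OC)c(Oc4ccc(-c5coc6c(Cl)c(OC)ccc6c5=O)cc4)c3)coc2c1 | intermediate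
18 | Bisoflavolin K, 8-chloro-7-hydroxy-3-{4-[2-hydroxy-5-(7-hydroxy-4-oxo-4H-chromen-3-yl)phenoxy]phenyl}-4H-chromen-4-one | O=c1c(-c2ccc(O)c(Oc3ccc(-c4coc5c(Cl)c(O)ccc5c4=O)cc3)c2)coc2cc(O)ccc12 | target

## Step count and risks

Total step count: 12. Longest linear sequence: 9 steps (5 → 6 → 7 → 8 → 10 → 13 → 14 → 15 → 17 → 18, steps 3, 4, 5, 6, 8, 9, 10, 11, 12).

Least certain steps:

Step 10 (key step). The most likely failure is loss of the formyl groups by retro-Claisen-type cleavage during the reaction or work-up. A second is diversion of the benzylic cation in the chlorinated half, which is stabilised only by a para-aryloxy group: capture by fluoride, or debenzylative closure by the 2'-oxygen, so that one oxirane rearranges cleanly and the other does not. Fallback: set out from 13 and avoid the epoxide altogether. Oxidative 1,2-aryl shift with PhI(OH)OTs (a trivalent iodine reagent) in MeOH–HC(OMe)3 at rt adds methanol to each β-carbon and iodine to each α-carbon; the ring-B aryl group then moves from Cβ to Cα as iodobenzene leaves, giving the bis(dimethyl acetal) F1. Treatment of F1 with BCl3 and C6HMe5 in CH2Cl2 at −78 → 0 °C, then 2 M HCl in THF at 50 °C, removes the benzyl groups and closes both pyranones with loss of methanol, returning to the route at 17. This forms the C3–C1' bonds instead of the C3–C4 bonds and is known chemistry for 2'-benzyloxychalcones with electron-rich B rings.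

Step 11. Benzyl cations may be transferred to the electron-rich rings, or the formyl carbon may be lost before the phenol has closed on it, since the open-chain β-keto aldehyde must survive a strong Lewis acid. Fallback: set out from 15 and deformylate on purpose (aq. Na2CO3, EtOH, 60 °C) to the robust bis-deoxybenzoin F2. Debenzylation with BCl3 and C6HMe5 gives the bis(2-hydroxydeoxybenzoin) F3. Me2NCH(OMe)2 in toluene at 90 °C then reinstalls each C2 carbon as the bis-enaminone F4, which closes with loss of dimethylamine (completed with HCl in MeOH) and returns to the route at 17. The C3–C4 bonds made by the key step are kept; only the one-carbon unit is replaced.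

Step 8. The ketone enolate may add in conjugate fashion to the enone already present or to the new one, and hydroxide may cause retro-aldol exchange that scrambles the two aroyl groups between the two halves. Fallback: set out from 12 and 10 under kinetic control. LiN(SiMe3)2 in THF at −78 °C turns 12 into its lithium enolate, which adds 1,2 to the aldehyde of 10 to give the β-hydroxy ketone F5; dehydration of F5 with cat. p-TsOH in toluene at 60 °C returns to the route at 13. No free hydroxide and no equilibrating enolate are present.

Step 1 (with its consequence for step 2). The electron-rich aryl dioxolane may hydrolyse on work-up or handling; any 1 regenerated would give a symmetrical dialdehyde in step 2 and the distinction between the two formyl groups would be lost. Fallback: set out from 1 and distinguish the aldehydes by order of assembly, not by a protecting group. Claisen–Schmidt condensation of 1 with 12 (KOH, 3 equiv, EtOH, 50 °C; the phenoxide is meta to the formyl group and deactivates it little) gives the chalcone phenol F6. Addition–elimination of F6 with 3 (K2CO3, DMF, 100 °C) gives the chalcone aldehyde F7. Condensation of F7 with 8 (KOH, EtOH–THF, rt) returns to the route at 13.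

## Further compounds

F1 | step 10 | 1-[2-(benzyloxy)-4-methoxyphenyl]-2-[3-(4-{1-[2-(benzyloxy)-3-chloro-4-methoxyphenyl]-3,3-dimethoxy-1-oxopropan-2-yl}phenoxy)-4-methoxyphenyl]-3,3-dimethoxypropan-1-one (mixture at the two methine carbons) | COc1ccc(C(=O)C(C(OC)OC)c2ccc(OC)c(Oc3ccc(C(C(OC)OC)C(=O)c4ccc(OC)c(Cl)c4OCc4ccccc4)cc3)c2)c(OCc2ccccc2)c1
F2 | step 11 | 1-[2-(benzyloxy)-4-methoxyphenyl]-2-[3-(4-{2-[2-(benzyloxy)-3-chloro-4-methoxyphenyl]-2-oxoethyl}phenoxy)-4-methoxyphenyl]ethanone | COc1ccc(C(=O)Cc2ccc(OC)c(Oc3ccc(CC(=O)c4ccc(OC)c(Cl)c4OCc4ccccc4)cc3)c2)c(OCc2ccccc2)c1
F3 | step 11 | 2-[3-(4-{2-(3-chloro-2-hydroxy-4-methoxyphenyl)-2-oxoethyl}phenoxy)-4-methoxyphenyl]-1-(2-hydroxy-4-methoxyphenyl)ethanone | COc1ccc(C(=O)Cc2ccc(OC)c(Oc3ccc(CC(=O)c4ccc(OC)c(Cl)c4O)cc3)c2)c(O)c1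
F4 | step 11 | 2-[3-(4-{1-(3-chloro-2-hydroxy-4-methoxyphenyl)-3-(dimethylamino)-1-oxoprop-2-en-2-yl}phenoxy)-4-methoxyphenyl]-3-(dimethylamino)-1-(2-hydroxy-4-methoxyphenyl)prop-2-en-1-one (alkene geometry not fixed) | COc1ccc(C(=O)C(=CN(C)C)c2ccc(OC)c(Oc3ccc(C(=CN(C)C)C(=O)c4ccc(OC)c(Cl)c4O)cc3)c2)c(O)c1
F5 | step 8 | 1-[2-(benzyloxy)-4-methoxyphenyl]-3-[3-(4-{(E)-3-[2-(benzyloxy)-3-chloro-4-methoxyphenyl]-3-oxoprop-1-en-1-yl}phenoxy)-4-methoxyphenyl]-3-hydroxypropan-1-one (racemic) | COc1ccc(C(=O)CC(O)c2ccc(OC)c(Oc3ccc(/C=C/C(=O)c4ccc(OC)c(Cl)c4OCc4ccccc4)cc3)c2)c(OCc2ccccc2)c1
F6 | step 1 | (E)-1-[2-(benzyloxy)-4-methoxyphenyl]-3-(3-hydroxy-4-methoxyphenyl)prop-2-en-1-one | COc1ccc(C(=O)/C=C/c2ccc(OC)c(O)c2)c(OCc2ccccc2)c1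
F7 | step 1 | 4-(5-{(E)-3-[2-(benzyloxy)-4-methoxyphenyl]-3-oxoprop-1-en-1-yl}-2-methoxyphenoxy)benzaldehyde | COc1ccc(C(=O)/C=C/c2ccc(OC)c(Oc3ccc(C=O)cc3)c2)c(OCc2ccccc2)c1
A1 | alternative 1 | 8-chloro-7-methoxy-3-{4-[2-methoxy-5-(7-methoxy-4-oxo-4H-chromen-3-yl)phenoxy]phenyl}-4H-chromen-4-one (identical with 17) | COc1ccc2c(=O)c(-c3ccc(OC)c(Oc4ccc(-c5coc6c(Cl)c(OC)ccc6c5=O)cc4)c3)coc2c1
A2 | alternative 1 | (2Z)-2-[3-(4-{(1Z)-1-carboxy-2-(2-chloro-3-methoxyphenoxy)ethenyl}phenoxy)-4-methoxyphenyl]-3-(3-methoxyphenoxy)prop-2-enoic acid | COc1cccc(O/C=C(\C(=O)O)c2ccc(OC)c(Oc3ccc(/C(C(=O)O)=C/Oc4cccc(OC)c4Cl)cc3)c2)c1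
A3 | alternative 1 | 3-methoxyphenol | COc1cccc(O)c1
A4 | alternative 1 | 2-chloro-3-methoxyphenol | COc1cccc(O)c1Cl
A5 | alternative 2 | methyl coumalate (methyl 2-oxo-2H-pyran-5-carboxylate) | COC(=O)c1ccc(=O)oc1
A6 | alternative 2 | 2-[3-(ethynyloxy)-4-methoxyphenyl]-1,3-dioxolane | C#COc1cc(C2OCCO2)ccc1OC
A7 | alternative 2 | methyl 4-[5-(1,3-dioxolan-2-yl)-2-methoxyphenoxy]benzoate | COC(=O)c1ccc(Oc2cc(C3OCCO3)ccc2OC)cc1
A8 | alternative 3 | (E)-3-[3-(4-{(E)-3-(3-chloro-2-hydroxy-4-methoxyphenyl)-3-oxoprop-1-en-1-yl}phenoxy)-4-methoxyphenyl]-1-(2-hydroxy-4-methoxyphenyl)prop-2-en-1-one | COc1ccc(C(=O)/C=C/c2ccc(OC)c(Oc3ccc(/C=C/C(=O)c4ccc(OC)c(Cl)c4O)cc3)c2)c(O)c1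
A9 | alternative 3 | 2-[3-(4-{1-(3-chloro-2-hydroxy-4-methoxyphenyl)-3,3-dimethoxy-1-oxopropan-2-yl}phenoxy)-4-methoxyphenyl]-1-(2-hydroxy-4-methoxyphenyl)-3,3-dimethoxypropan-1-one (mixture at the two methine carbons) | COc1ccc(C(=O)C(C(OC)OC)c2ccc(OC)c(Oc3ccc(C(C(OC)OC)C(=O)c4ccc(OC)c(Cl)c4O)cc3)c2)c(O)c1
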